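**Plan**

- Reading of the target: ent-epiafzelechin-(4β→8)-epiafzelechin-(4α→8)-(2S,3S,4R)-2-(4-hydroxyphenyl)chromane-3,4,5,7-tetrol, with units T (top), M (middle) and B (terminal 3,4-diol). Every pyran ring is 2,3-cis, both interflavan bonds are cis to O3 of their upper unit, and the diol of B is 3,4-trans.
- Retrosynthesis cuts, in order: the O1–C8a aryl ether of ring C of B (alkoxide on aryl fluoride), the C4–C4a bond of B (aryl Grignard on an α-benzyloxy aldehyde), and the M-C4–B-C8 bond (arylmagnesium chloride with LaCl3·2LiCl on the 4-ketone, then ionic hydrogenation). The same three cuts are then made for M (its C4–aryl bond through the aryllithium), and the two ring cuts for T. Every ring A is 1,3-bis(benzyloxy)-5-fluorobenzene, brominated once or twice next to fluorine.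
- Forward: ring C of T is closed and oxidized to the 4-ketone; the dibromo arene is added to it and the carbinol reduced; the second bromide brings in the C2–C3–C4 chain of M, whose ring C is closed and oxidized. The cycle is repeated for B, whose ring C is closed last on the complete trimer skeleton, before debenzylation and desilylation.
- Stereochemistry: C2 and C3 of each unit come from Evans syn glycolate aldols ((R)-auxiliary for T and B, (S)-auxiliary for M). C4 of T and M comes from hydride delivery to the C4 cation anti to the axial 3-benzyloxy group (all-cis), and C4 of B from Cram-chelate addition. C2 is kept in every ring closure because its C–O bond is never broken.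
- Enabling feature: in ring A of B, C8a (the carbon that carries O1) lies between C8 (bearing M-C4) and C4a (bearing C4) and is meta to the oxygens on C5 and C7. A fluorine there is flanked by the two positions that are brominated and metalated in turn, survives both, and is then displaced by the C2 oxygen. That oxygen is unmasked by a 1,5 silyl shift across the O2/O4 1,3-diol, which at the same time protects the labile benzylic O4.

Key step: step 27

Remark: the C4 carbinol centres made in steps 14 and 20 are erased by oxidation (steps 17 and 23); compounds 22–24 and 30–32 are written as the chelation-controlled isomers, and their C4 epimers would pass through the same steps.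

**Route**

Step 1
Reactants: 1 1,3,5-trifluorobenzene
Product: 2 1,3-bis(benzyloxy)-5-fluorobenzene
Conditions: BnOH (2.1 equiv), NaH, NMP, 0 → 90 °C
Reagents that add atoms: benzyl alcohol, OCc1ccccc1
Why: Double SNAr of sodium benzyl oxide on the trifluoroarene, where each alkoxy group slows the next substitution so that the third fluorine is kept.

Step 2
Reactants: 2 1,3-bis(benzyloxy)-5-fluorobenzene
Product: 3 1,5-bis(benzyloxy)-2-bromo-3-fluorobenzene
Conditions: NBS (1.0 equiv), MeCN, 0 °C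
Reagents that add atoms: N-bromosuccinimide, O=C1CCC(=O)N1Br
Why: Electrophilic aromatic bromination goes para to one benzyloxy group and ortho to the other, the site next to fluorine, as in resorcinol diethers where the position between the two ether groups reacts last.

Step 3
Reactants: 2 1,3-bis(benzyloxy)-5-fluorobenzene
Product: 4 1,5-bis(benzyloxy)-2,4-dibromo-3-fluorobenzene
Conditions: NBS (2.1 equiv), MeCN, rt
Reagents that add atoms: N-bromosuccinimide, O=C1CCC(=O)N1Br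
Why: The same electrophilic bromination run twice puts bromine on both carbons that flank fluorine, each para to one benzyloxy group.

Step 4
Reactants: 5 (R)-4-benzyloxazolidin-2-one; 6 (benzyloxy)acetyl chloride
Product: 7 (R)-4-benzyl-3-[(benzyloxy)acetyl]oxazolidin-2-one
Conditions: Et3N, DMAP (cat.), CH2Cl2, 0 °C → rt
Reagents that add atoms: none
Why: DMAP-catalysed N-acylation of the oxazolidinone by the acid chloride gives the glycolate imide.

Step 5
Reactants: 7 (R)-glycolate imide; 8 4-(benzyloxy)benzaldehyde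
Product: 10 (R)-4-benzyl-3-[(2R,3S)-2-(benzyloxy)-3-[4-(benzyloxy)phenyl]-3-hydroxypropanoyl]oxazolidin-2-one, via Z boron enolate 9 (not isolated)
Conditions: Bu2BOTf, i-Pr2NEt, CH2Cl2, −78 → 0 °C; then 8, −78 → 0 °C; pH 7 buffer, MeOH, H2O2
Reagents that add atoms: none
Why: Evans syn aldol reaction in which the Z boron enolate 9 reacts through a Zimmerman–Traxler chair on the face away from the auxiliary benzyl group, setting C2 (R) and C3 (S) together as the 2,3-syn pair.

Step 6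
Reactants: 10 (2R,3S) aldol adduct
Product: 11 (R)-4-benzyl-3-[(2R,3S)-2-(benzyloxy)-3-[4-(benzyloxy)phenyl]-3-[(tert-butyldimethylsilyl)oxy]propanoyl]oxazolidin-2-one
Conditions: TBSOTf, 2,6-lutidine, CH2Cl2, −78 → 0 °C
Reagents that add atoms: tert-butyldimethylsilyl trifluoromethanesulfonate, CC(C)(C)[Si](C)(C)OS(=O)(=O)C(F)(F)F
Why: Silylation of the secondary benzylic alcohol with the silyl triflate and a hindered base touches no stereocentre.

Step 7
Reactants: 11 silylated imide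
Product: 12 (2S,3S)-2-(benzyloxy)-3-[4-(benzyloxy)phenyl]-3-[(tert-butyldimethylsilyl)oxy]propan-1-ol
Conditions: LiBH4, MeOH (1 equiv), THF, 0 °C
Reagents that add atoms: none
Why: Reductive cleavage of the N-acyl oxazolidinone with LiBH4 gives the primary alcohol and returns the auxiliary.

Step 8
Reactants: 12 primary alcohol
Product: 13 (2R,3S)-2-(benzyloxy)-3-[4-(benzyloxy)phenyl]-3-[(tert-butyldimethylsilyl)oxy]propanal
Conditions: Dess–Martin periodinane, pyridine, CH2Cl2, 0 °C → rt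
Reagents that add atoms: none
Why: Dess–Martin oxidation gives the α-benzyloxy aldehyde under buffered, non-enolizing conditions, so C2 should not epimerize; the aldehyde is used without storage.

Step 9
Reactants: 14 (S)-4-benzyloxazolidin-2-one; 6 (benzyloxy)acetyl chloride
Product: 15 (S)-4-benzyl-3-[(benzyloxy)acetyl]oxazolidin-2-one
Conditions: Et3N, DMAP (cat.), CH2Cl2, 0 °C → rt
Reagents that add atoms: none
Why: DMAP-catalysed N-acylation, as in step 4, in the enantiomeric series.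

Step 10
Reactants: 15 (S)-glycolate imide; 8 4-(benzyloxy)benzaldehyde
Product: 17 (S)-4-benzyl-3-[(2S,3R)-2-(benzyloxy)-3-[4-(benzyloxy)phenyl]-3-hydroxypropanoyl]oxazolidin-2-one, via Z boron enolate 16 (not isolated)
Conditions: Bu2BOTf, i-Pr2NEt, CH2Cl2, −78 → 0 °C; then 8, −78 → 0 °C; pH 7 buffer, MeOH, H2O2
Reagents that add atoms: none
Why: Evans syn aldol reaction as in step 5, with the (S)-auxiliary setting C2 (S) and C3 (R).

Step 11
Reactants: 17 (2S,3R) aldol adduct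
Product: 18 (S)-4-benzyl-3-[(2S,3R)-2-(benzyloxy)-3-[4-(benzyloxy)phenyl]-3-[(tert-butyldimethylsilyl)oxy]propanoyl]oxazolidin-2-one
Conditions: TBSOTf, 2,6-lutidine, CH2Cl2, −78 → 0 °C
Reagents that add atoms: tert-butyldimethylsilyl trifluoromethanesulfonate, CC(C)(C)[Si](C)(C)OS(=O)(=O)C(F)(F)F
Why: Silylation of the secondary benzylic alcohol, as in step 6.

Step 12
Reactants: 18 silylated imide
Product: 19 (2R,3R)-2-(benzyloxy)-3-[4-(benzyloxy)phenyl]-3-[(tert-butyldimethylsilyl)oxy]propan-1-ol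
Conditions: LiBH4, MeOH (1 equiv), THF, 0 °C
Reagents that add atoms: none
Why: Reductive cleavage of the imide with LiBH4, as in step 7.

Step 13
Reactants: 19 primary alcohol
Product: 20 (2S,3R)-2-(benzyloxy)-3-[4-(benzyloxy)phenyl]-3-[(tert-butyldimethylsilyl)oxy]propanal
Conditions: Dess–Martin periodinane, pyridine, CH2Cl2, 0 °C → rt
Reagents that add atoms: none
Why: Dess–Martin oxidation, as in step 8.

Step 14
Reactants: 3 monobromo fluoroarene; 13 (2R,3S) aldehyde
Product: 22 (1R,2S,3S)-2-(benzyloxy)-3-[4-(benzyloxy)phenyl]-1-[2,4-bis(benzyloxy)-6-fluorophenyl]-3-[(tert-butyldimethylsilyl)oxy]propan-1-ol, via arylmagnesium chloride 21 (not isolated)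
Conditions: i-PrMgCl·LiCl, THF, 0 °C; then 13, MgBr2·OEt2, CH2Cl2, −78 → −20 °C
Reagents that add atoms: none
Why: Bromine–magnesium exchange and 1,2-addition of the aryl Grignard reagent to the aldehyde held as a five-membered magnesium chelate with the α-benzyloxy group (Cram-chelate control, 1,2-syn); the new centre is oxidized in step 17, so its configuration does not matter here.

Step 15
Reactants: 22 unit T carbinol
Product: 23 (1R,2R,3S)-2-(benzyloxy)-3-[4-(benzyloxy)phenyl]-1-[2,4-bis(benzyloxy)-6-fluorophenyl]propane-1,3-diol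
Conditions: Bu4NF, THF, 0 °C → rt
Reagents that add atoms: none
Why: Fluoride cleavage of the silyl ether frees the hydroxyl that becomes O1.

Step 16
Reactants: 23 unit T diol
Product: 24 (2S,3S,4R)-3,5,7-tris(benzyloxy)-2-[4-(benzyloxy)phenyl]chroman-4-ol
Conditions: KN(SiMe3)2 (1.2 equiv), THF/DMPU, 0 → 50 °C
Reagents that add atoms: none
Why: Intramolecular SNAr etherification of the benzylic alkoxide on the aryl fluoride, the known route from 2-fluoroaryl alkanols to chromans and flavans, closes ring C; only the O2 alkoxide can form a six-membered ring and the C–O bond at C2 is untouched, so the 2,3-cis relation from the aldol is kept.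

Step 17
Reactants: 24 unit T flavan-4-ol
Product: 25 (2S,3R)-3,5,7-tris(benzyloxy)-2-[4-(benzyloxy)phenyl]chroman-4-one
Conditions: Dess–Martin periodinane, pyridine, CH2Cl2, 0 °C → rt
Reagents that add atoms: none
Why: Dess–Martin oxidation of the benzylic alcohol gives the 2,3-cis 4-ketone without base, so the epimerizable C3 should not be disturbed.

Step 18
Reactants: 4 dibromo fluoroarene; 25 unit T ketone
Product: 27 (2S,3R,4R)-3,5,7-tris(benzyloxy)-2-[4-(benzyloxy)phenyl]-4-[4,6-bis(benzyloxy)-3-bromo-2-fluorophenyl]chroman-4-ol, via aryllithium 26 (not isolated)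
Conditions: n-BuLi (1.0 equiv per 4), THF, −78 °C; then 25, −78 °C
Reagents that add atoms: none
Why: Bromine–lithium exchange of one bromide at −78 °C, where the ortho-fluoro aryllithium does not yet lose LiF, and 1,2-addition to the ketone anti to the axial 3-benzyloxy group; the carbinol configuration is erased in step 19.

Step 19
Reactants: 27 tertiary carbinol
Product: 28 (2S,3S,4R)-3,5,7-tris(benzyloxy)-2-[4-(benzyloxy)phenyl]-4-[4,6-bis(benzyloxy)-3-bromo-2-fluorophenyl]chromane (all-cis)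
Conditions: Bu3SnH, CF3CO2H, CH2Cl2, −78 → 0 °C
Reagents that add atoms: none
Why: Ionic hydrogenation in which acid ionizes the tertiary, doubly benzylic alcohol and Bu3SnH delivers hydride to the cation anti to the axial 3-benzyloxy group, leaving the new C4–aryl bond cis to O3 and to the 2-aryl group.

Step 20
Reactants: 28 unit T aryl bromide; 20 (2S,3R) aldehyde
Product: 30 (1S,2R,3R)-2-(benzyloxy)-3-[4-(benzyloxy)phenyl]-1-{4,6-bis(benzyloxy)-2-fluoro-3-[(2S,3S,4R)-3,5,7-tris(benzyloxy)-2-(4-benzyloxyphenyl)chroman-4-yl]phenyl}-3-[(tert-butyldimethylsilyl)oxy]propan-1-ol, via arylmagnesium chloride 29 (not isolated)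
Conditions: i-PrMgCl·LiCl, THF, 0 °C; then 20, MgBr2·OEt2, CH2Cl2, −78 → −20 °C
Reagents that add atoms: none
Why: Bromine–magnesium exchange and Cram-chelate 1,2-addition as in step 14; the new carbinol centre is oxidized in step 23.

Step 21
Reactants: 30 unit M carbinol
Product: 31 (1S,2S,3R)-2-(benzyloxy)-3-[4-(benzyloxy)phenyl]-1-{4,6-bis(benzyloxy)-2-fluoro-3-[(2S,3S,4R)-3,5,7-tris(benzyloxy)-2-(4-benzyloxyphenyl)chroman-4-yl]phenyl}propane-1,3-diol
Conditions: Bu4NF, THF, 0 °C → rt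
Reagents that add atoms: none
Why: Fluoride cleavage of the silyl ether, as in step 15.

Step 22
Reactants: 31 unit M diol
Product: 32 octa-O-benzyl ent-epiafzelechin-(4β→8)-epiafzelechin-4β-ol
Conditions: KN(SiMe3)2 (1.2 equiv), THF/DMPU, 0 → 50 °C
Reagents that add atoms: none
Why: Intramolecular SNAr etherification as in step 16 closes ring C of M with retention at C2, giving the (2R,3R) 2,3-cis unit.

Step 23
Reactants: 32 dimer 4-ol
Product: 33 octa-O-benzyl dimer 4-ketone (unit M: (2R,3S)-chroman-4-one)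
Conditions: Dess–Martin periodinane, pyridine, CH2Cl2, 0 °C → rt
Reagents that add atoms: none
Why: Dess–Martin oxidation of the only free hydroxyl gives the 2,3-cis 4-ketone of M without base.

Step 24
Reactants: 4 dibromo fluoroarene; 33 dimer 4-ketone
Product: 35 dimer tertiary carbinol (M-C4 bears OH cis to 3-OBn and the 4,6-bis(benzyloxy)-3-bromo-2-fluorophenyl group), via arylmagnesium chloride 34 (not isolated)
Conditions: i-PrMgCl·LiCl (1.0 equiv per 4), THF, −15 → 0 °C; then 33, LaCl3·2LiCl (0.3 equiv), THF, 0 °C → rt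
Reagents that add atoms: none
Why: Bromine–magnesium exchange of one bromide of 4 gives an ortho-fluoro arylmagnesium chloride that, unlike the aryllithium, does not lose fluoride at 0 °C, and its LaCl3·2LiCl-promoted 1,2-addition to the larger, enolizable ketone (lanthanide-assisted Grignard addition) should suppress enolization at C3 during the longer reaction time; attack comes anti to the axial 3-benzyloxy group and the carbinol configuration is erased in step 25.

Step 25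
Reactants: 35 dimer tertiary carbinol
Product: 36 dimer aryl bromide (M-C4 aryl bond α, cis to 3-OBn and to the 2-aryl group)
Conditions: Bu3SnH, CF3CO2H, CH2Cl2, −78 → 0 °C
Reagents that add atoms: none
Why: Ionic hydrogenation as in step 19; hydride adds to the M-C4 cation anti to the axial 3-benzyloxy group and sets the all-cis unit M.

Step 26
Reactants: 36 dimer aryl bromide; 13 (2R,3S) aldehyde
Product: 38 trimer-stage carbinol (chain (1R,2S,3S), with C1–OH free, C2–OBn and C3–OTBS), via arylmagnesium chloride 37 (not isolated)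
Conditions: i-PrMgCl·LiCl, THF, 0 °C; then 13, MgBr2·OEt2, CH2Cl2, −78 → −20 °C
Reagents that add atoms: none
Why: Bromine–magnesium exchange and Cram-chelate 1,2-addition to the α-benzyloxy aldehyde; attack on the chelate from the side of the α-hydrogen sets C4 of unit B as R (3,4-syn), which becomes the 3,4-trans diol once the ring is closed.

Step 27
Reactants: 38 trimer-stage carbinol
Product: 41 dodeca-O-benzyl 4-O-(tert-butyldimethylsilyl) trimer, via potassium C4-alkoxide 39 (not isolated), via silyl-shifted potassium C2-alkoxide 40 (not isolated)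
Conditions: KN(SiMe3)2 (1.1 equiv), THF/DMPU, −20 → 45 °C
Reagents that add atoms: none
Why: Proposed new method: KN(SiMe3)2 deprotonates the C4 hydroxyl to alkoxide 39, whose 1,5 oxygen-to-oxygen silyl shift through a six-membered pentacoordinate silicate moves the silyl group from O2 to O4 and frees the C2 alkoxide 40, which attacks C8a of ring A and expels fluoride through a Meisenheimer complex. The closest known reaction types are the base-induced silyl migration between the oxygens of a 1,3-diol monosilyl ether and the intramolecular SNAr etherification of an alkoxide with an aryl fluoride that gives chromans and flavans (steps 16 and 22); running both in one operation is what is new. Ring C of unit B closes in a 6-exo-trig addition–elimination at the sp2 carbon C8a, with fluoride as the only leaving group. No stereocentre is made: C2, C3 and C4 come from aldehyde 13 and step 26, and because the C2–O bond is never broken the 2,3-cis arrangement, which a closure through a C2 cation would lose, is kept. The step needs the C2 oxygen alone to reach C8a; this is secured because O3 is a benzyl ether, O4 could only form a four-membered ring, and the irreversible substitution drains the silyl-shift equilibrium. The fluoride at C8a is activated inductively by the meta benzyloxy groups on C5 and C7, and the silyl group ends on the acid-labile benzylic O4, where it is wanted for step 28.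

Step 28
Reactants: 41 protected trimer
Product: 42 4-O-(tert-butyldimethylsilyl) ether of the target (all phenols and the three 3-hydroxyls free)
Conditions: H2 (1 atm), Pd(OH)2/C, THF/EtOAc, rt
Reagents that add atoms: none
Why: Hydrogenolysis of all twelve benzyl ethers, in which the bulky silyl ether shields the benzylic C4–O bond of unit B and the solvent is kept free of methanol and acid so that the silyl ether stays on.

Step 29
Reactants: 42 4-O-silyl trimer
Product: 43 ent-epiafzelechin-(4β→8)-epiafzelechin-(4α→8)-(2S,3S,4R)-2-(4-hydroxyphenyl)chromane-3,4,5,7-tetrol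
Conditions: Bu4NF, AcOH (1:1), THF, 0 °C → rt
Reagents that add atoms: none
Why: Fluoride desilylation buffered with acetic acid frees the 4-hydroxyl under near-neutral conditions, which the acid- and base-sensitive benzylic carbinol of the phloroglucinol ring should tolerate.

**Compound list**

1 | 1,3,5-trifluorobenzene | Fc1cc(F)cc(F)c1 | starting material
2 | 1,3-bis(benzyloxy)-5-fluorobenzene | Fc1cc(OCc2ccccc2)cc(OCc2ccccc2)c1 | intermediate
3 | 1,5-bis(benzyloxy)-2-bromo-3-fluorobenzene | Fc1cc(OCc2ccccc2)cc(OCc2ccccc2)c1Br | intermediate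
4 | 1,5-bis(benzyloxy)-2,4-dibromo-3-fluorobenzene | Fc1c(Br)c(OCc2ccccc2)cc(OCc2ccccc2)c1Br | intermediate
5 | (R)-4-benzyloxazolidin-2-one | O=C1N[C@H](Cc2ccccc2)CO1 | starting material
6 | (benzyloxy)acetyl chloride | O=C(Cl)COCc1ccccc1 | starting material
7 | (R)-4-benzyl-3-[(benzyloxy)acetyl]oxazolidin-2-one | O=C1OC[C@@H](Cc2ccccc2)N1C(=O)COCc1ccccc1 | intermediate
8 | 4-(benzyloxy)benzaldehyde | O=Cc1ccc(OCc2ccccc2)cc1 | starting material
9 | Z dibutylboron enolate of 7 | CCCCB(CCCC)O/C(=C\OCc1ccccc1)N1[C@H](Cc2ccccc2)COC1=O | intermediate (not isolated)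
10 | (R)-4-benzyl-3-[(2R,3S)-2-(benzyloxy)-3-[4-(benzyloxy)phenyl]-3-hydroxypropanoyl]oxazolidin-2-one | O=C1OC[C@@H](Cc2ccccc2)N1C(=O)[C@H](OCc1ccccc1)[C@@H](O)c1ccc(OCc2ccccc2)cc1 | intermediate
11 | (R)-4-benzyl-3-[(2R,3S)-2-(benzyloxy)-3-[4-(benzyloxy)phenyl]-3-[(tert-butyldimethylsilyl)oxy]propanoyl]oxazolidin-2-one | O=C1OC[C@@H](Cc2ccccc2)N1C(=O)[C@H](OCc1ccccc1)[C@@H](O[Si](C)(C)C(C)(C)C)c1ccc(OCc2ccccc2)cc1 | intermediate
12 | (2S,3S)-2-(benzyloxy)-3-[4-(benzyloxy)phenyl]-3-[(tert-butyldimethylsilyl)oxy]propan-1-ol | OC[C@H](OCc1ccccc1)[C@@H](O[Si](C)(C)C(C)(C)C)c1ccc(OCc2ccccc2)cc1 | intermediate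
13 | (2R,3S)-2-(benzyloxy)-3-[4-(benzyloxy)phenyl]-3-[(tert-butyldimethylsilyl)oxy]propanal | O=C[C@H](OCc1ccccc1)[C@@H](O[Si](C)(C)C(C)(C)C)c1ccc(OCc2ccccc2)cc1 | intermediate
14 | (S)-4-benzyloxazolidin-2-one | O=C1N[C@@H](Cc2ccccc2)CO1 | starting material
15 | (S)-4-benzyl-3-[(benzyloxy)acetyl]oxazolidin-2-one | O=C1OC[C@H](Cc2ccccc2)N1C(=O)COCc1ccccc1 | intermediate
16 | Z dibutylboron enolate of 15 | CCCCB(CCCC)O/C(=C\OCc1ccccc1)N1[C@@H](Cc2ccccc2)COC1=O | intermediate (not isolated)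
17 | (S)-4-benzyl-3-[(2S,3R)-2-(benzyloxy)-3-[4-(benzyloxy)phenyl]-3-hydroxypropanoyl]oxazolidin-2-one | O=C1OC[C@H](Cc2ccccc2)N1C(=O)[C@@H](OCc1ccccc1)[C@H](O)c1ccc(OCc2ccccc2)cc1 | intermediate
18 | (S)-4-benzyl-3-[(2S,3R)-2-(benzyloxy)-3-[4-(benzyloxy)phenyl]-3-[(tert-butyldimethylsilyl)oxy]propanoyl]oxazolidin-2-one | O=C1OC[C@H](Cc2ccccc2)N1C(=O)[C@@H](OCc1ccccc1)[C@H](O[Si](C)(C)C(C)(C)C)c1ccc(OCc2ccccc2)cc1 | intermediate
19 | (2R,3R)-2-(benzyloxy)-3-[4-(benzyloxy)phenyl]-3-[(tert-butyldimethylsilyl)oxy]propan-1-ol | OC[C@@H](OCc1ccccc1)[C@H](O[Si](C)(C)C(C)(C)C)c1ccc(OCc2ccccc2)cc1 | intermediate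
20 | (2S,3R)-2-(benzyloxy)-3-[4-(benzyloxy)phenyl]-3-[(tert-butyldimethylsilyl)oxy]propanal | O=C[C@@H](OCc1ccccc1)[C@H](O[Si](C)(C)C(C)(C)C)c1ccc(OCc2ccccc2)cc1 | intermediate
21 | [2,4-bis(benzyloxy)-6-fluorophenyl]magnesium chloride | Fc1cc(OCc2ccccc2)cc(OCc2ccccc2)c1[Mg]Cl | intermediate (not isolated)
22 | (1R,2S,3S)-2-(benzyloxy)-3-[4-(benzyloxy)phenyl]-1-[2,4-bis(benzyloxy)-6-fluorophenyl]-3-[(tert-butyldimethylsilyl)oxy]propan-1-ol | Fc1cc(OCc2ccccc2)cc(OCc2ccccc2)c1[C@@H](O)[C@H](OCc1ccccc1)[C@@H](O[Si](C)(C)C(C)(C)C)c1ccc(OCc2ccccc2)cc1 | intermediate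
23 | (1R,2R,3S)-2-(benzyloxy)-3-[4-(benzyloxy)phenyl]-1-[2,4-bis(benzyloxy)-6-fluorophenyl]propane-1,3-diol | Fc1cc(OCc2ccccc2)cc(OCc2ccccc2)c1[C@@H](O)[C@H](OCc1ccccc1)[C@@H](O)c1ccc(OCc2ccccc2)cc1 | intermediate
24 | (2S,3S,4R)-3,5,7-tris(benzyloxy)-2-[4-(benzyloxy)phenyl]chroman-4-ol (unit T, 2,3-cis) | c1c(OCc5ccccc5)cc(OCc5ccccc5)c2c1O[C@@H](c1ccc(OCc5ccccc5)cc1)[C@@H](OCc5ccccc5)[C@@H]2O | intermediate
25 | (2S,3R)-3,5,7-tris(benzyloxy)-2-[4-(benzyloxy)phenyl]chroman-4-one (unit T ketone, 2,3-cis) | c1c(OCc5ccccc5)cc(OCc5ccccc5)c2c1O[C@@H](c1ccc(OCc5ccccc5)cc1)[C@@H](OCc5ccccc5)C2=O | intermediate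
26 | [4,6-bis(benzyloxy)-3-bromo-2-fluorophenyl]lithium | [Li]c1c(F)c(Br)c(OCc2ccccc2)cc1OCc1ccccc1 | intermediate (not isolated)
27 | (2S,3R,4R)-3,5,7-tris(benzyloxy)-2-[4-(benzyloxy)phenyl]-4-[4,6-bis(benzyloxy)-3-bromo-2-fluorophenyl]chroman-4-ol (4-OH cis to 3-OBn) | Fc1c(Br)c(OCc5ccccc5)cc(OCc5ccccc5)c1[C@]3(O)c4c(OCc5ccccc5)cc(OCc5ccccc5)cc4O[C@@H](c4ccc(OCc5ccccc5)cc4)[C@H]3OCc5ccccc5 | intermediate
28 | (2S,3S,4R)-3,5,7-tris(benzyloxy)-2-[4-(benzyloxy)phenyl]-4-[4,6-bis(benzyloxy)-3-bromo-2-fluorophenyl]chromane (all-cis) | Fc1c(Br)c(OCc5ccccc5)cc(OCc5ccccc5)c1[C@H]3c4c(OCc5ccccc5)cc(OCc5ccccc5)cc4O[C@@H](c4ccc(OCc5ccccc5)cc4)[C@H]3OCc5ccccc5 | intermediate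
29 | {4,6-bis(benzyloxy)-2-fluoro-3-[(2S,3S,4R)-3,5,7-tris(benzyloxy)-2-(4-benzyloxyphenyl)chroman-4-yl]phenyl}magnesium chloride | Fc1c([Mg]Cl)c(OCc5ccccc5)cc(OCc5ccccc5)c1[C@H]3c4c(OCc5ccccc5)cc(OCc5ccccc5)cc4O[C@@H](c4ccc(OCc5ccccc5)cc4)[C@H]3OCc5ccccc5 | intermediate (not isolated)
30 | (1S,2R,3R)-2-(benzyloxy)-3-[4-(benzyloxy)phenyl]-1-{4,6-bis(benzyloxy)-2-fluoro-3-[(2S,3S,4R)-3,5,7-tris(benzyloxy)-2-(4-benzyloxyphenyl)chroman-4-yl]phenyl}-3-[(tert-butyldimethylsilyl)oxy]propan-1-ol | Fc1c([C@H](O)[C@@H](OCc5ccccc5)[C@H](O[Si](C)(C)C(C)(C)C)c6ccc(OCc5ccccc5)cc6)c(OCc5ccccc5)cc(OCc5ccccc5)c1[C@H]3c4c(OCc5ccccc5)cc(OCc5ccccc5)cc4O[C@@H](c4ccc(OCc5ccccc5)cc4)[C@H]3OCc5ccccc5 | intermediate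
31 | (1S,2S,3R)-2-(benzyloxy)-3-[4-(benzyloxy)phenyl]-1-{4,6-bis(benzyloxy)-2-fluoro-3-[(2S,3S,4R)-3,5,7-tris(benzyloxy)-2-(4-benzyloxyphenyl)chroman-4-yl]phenyl}propane-1,3-diol | Fc1c([C@H](O)[C@@H](OCc5ccccc5)[C@H](O)c6ccc(OCc5ccccc5)cc6)c(OCc5ccccc5)cc(OCc5ccccc5)c1[C@H]3c4c(OCc5ccccc5)cc(OCc5ccccc5)cc4O[C@@H](c4ccc(OCc5ccccc5)cc4)[C@H]3OCc5ccccc5 | intermediate
32 | octa-O-benzyl ent-epiafzelechin-(4β→8)-epiafzelechin-4β-ol: (2R,3R,4S)-3,5,7-tris(benzyloxy)-2-[4-(benzyloxy)phenyl]-8-[(2S,3S)-3,5,7-tris(benzyloxy)-2-(4-benzyloxyphenyl)chroman-4-yl]chroman-4-ol, upper unit all-cis | c5ccccc5COc1ccc([C@H]2Oc3c(c(OCc5ccccc5)cc(OCc5ccccc5)c3[C@H]3c4c(OCc5ccccc5)cc(OCc5ccccc5)cc4O[C@@H](c4ccc(OCc5ccccc5)cc4)[C@H]3OCc5ccccc5)[C@H](O)[C@H]2OCc5ccccc5)cc1 | intermediate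
33 | octa-O-benzyl dimer 4-ketone: (2R,3S)-chroman-4-one of unit M (2,3-cis) carrying the all-cis unit T at C8 | c5ccccc5COc1ccc([C@H]2Oc3c(c(OCc5ccccc5)cc(OCc5ccccc5)c3[C@H]3c4c(OCc5ccccc5)cc(OCc5ccccc5)cc4O[C@@H](c4ccc(OCc5ccccc5)cc4)[C@H]3OCc5ccccc5)C(=O)[C@H]2OCc5ccccc5)cc1 | intermediate
34 | [4,6-bis(benzyloxy)-3-bromo-2-fluorophenyl]magnesium chloride | Cl[Mg]c1c(F)c(Br)c(OCc2ccccc2)cc1OCc1ccccc1 | intermediate (not isolated)
35 | dimer tertiary carbinol: unit M (2R,3S,4S)-4-[4,6-bis(benzyloxy)-3-bromo-2-fluorophenyl]chroman-4-ol, 4-OH cis to 3-OBn, unit T at C8 | c5ccccc5COc1ccc([C@H]2Oc3c(c(OCc5ccccc5)cc(OCc5ccccc5)c3[C@H]3c4c(OCc5ccccc5)cc(OCc5ccccc5)cc4O[C@@H](c4ccc(OCc5ccccc5)cc4)[C@H]3OCc5ccccc5)[C@](O)(c3c(OCc5ccccc5)cc(OCc5ccccc5)c(Br)c3F)[C@H]2OCc5ccccc5)cc1 | intermediate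
36 | dimer aryl bromide: unit M (2R,3R,4S)-4-[4,6-bis(benzyloxy)-3-bromo-2-fluorophenyl]chromane, all-cis, unit T at C8 | c5ccccc5COc1ccc([C@H]2Oc3c(c(OCc5ccccc5)cc(OCc5ccccc5)c3[C@H]3c4c(OCc5ccccc5)cc(OCc5ccccc5)cc4O[C@@H](c4ccc(OCc5ccccc5)cc4)[C@H]3OCc5ccccc5)[C@@H](c3c(OCc5ccccc5)cc(OCc5ccccc5)c(Br)c3F)[C@H]2OCc5ccccc5)cc1 | intermediate
37 | arylmagnesium chloride from 36 (MgCl in place of Br) | c5ccccc5COc1ccc([C@H]2Oc3c(c(OCc5ccccc5)cc(OCc5ccccc5)c3[C@H]3c4c(OCc5ccccc5)cc(OCc5ccccc5)cc4O[C@@H](c4ccc(OCc5ccccc5)cc4)[C@H]3OCc5ccccc5)[C@@H](c3c(OCc5ccccc5)cc(OCc5ccccc5)c([Mg]Cl)c3F)[C@H]2OCc5ccccc5)cc1 | intermediate (not isolated)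
38 | trimer-stage carbinol: 36 with the bromine replaced by a (1R,2S,3S)-2-(benzyloxy)-3-[4-(benzyloxy)phenyl]-3-[(tert-butyldimethylsilyl)oxy]-1-hydroxypropyl chain | c5ccccc5COc1ccc([C@H]2Oc3c(c(OCc5ccccc5)cc(OCc5ccccc5)c3[C@H]3c4c(OCc5ccccc5)cc(OCc5ccccc5)cc4O[C@@H](c4ccc(OCc5ccccc5)cc4)[C@H]3OCc5ccccc5)[C@@H](c3c(OCc5ccccc5)cc(OCc5ccccc5)c([C@@H](O)[C@H](OCc5ccccc5)[C@@H](O[Si](C)(C)C(C)(C)C)c6ccc(OCc5ccccc5)cc6)c3F)[C@H]2OCc5ccccc5)cc1 | intermediate
39 | potassium C4-alkoxide of 38 | [K+].c5ccccc5COc1ccc([C@H]2Oc3c(c(OCc5ccccc5)cc(OCc5ccccc5)c3[C@H]3c4c(OCc5ccccc5)cc(OCc5ccccc5)cc4O[C@@H](c4ccc(OCc5ccccc5)cc4)[C@H]3OCc5ccccc5)[C@@H](c3c(OCc5ccccc5)cc(OCc5ccccc5)c([C@@H]([O-])[C@H](OCc5ccccc5)[C@@H](O[Si](C)(C)C(C)(C)C)c6ccc(OCc5ccccc5)cc6)c3F)[C@H]2OCc5ccccc5)cc1 | intermediate (not isolated)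
40 | silyl-shifted potassium C2-alkoxide (silyl on O4, alkoxide on O2) | [K+].c5ccccc5COc1ccc([C@H]2Oc3c(c(OCc5ccccc5)cc(OCc5ccccc5)c3[C@H]3c4c(OCc5ccccc5)cc(OCc5ccccc5)cc4O[C@@H](c4ccc(OCc5ccccc5)cc4)[C@H]3OCc5ccccc5)[C@@H](c3c(OCc5ccccc5)cc(OCc5ccccc5)c([C@@H](O[Si](C)(C)C(C)(C)C)[C@H](OCc5ccccc5)[C@@H]([O-])c6ccc(OCc5ccccc5)cc6)c3F)[C@H]2OCc5ccccc5)cc1 | intermediate (not isolated)
41 | dodeca-O-benzyl 4-O-(tert-butyldimethylsilyl) derivative of the target (unit B: (2S,3R,4R), 2,3-cis-3,4-trans) | c5ccccc5COc1ccc([C@H]2Oc3c(c(OCc5ccccc5)cc(OCc5ccccc5)c3[C@H]3c4c(OCc5ccccc5)cc(OCc5ccccc5)cc4O[C@@H](c4ccc(OCc5ccccc5)cc4)[C@H]3OCc5ccccc5)[C@@H](c3c(OCc5ccccc5)cc(OCc5ccccc5)c4c3O[C@@H](c3ccc(OCc5ccccc5)cc3)[C@@H](OCc5ccccc5)[C@@H]4O[Si](C)(C)C(C)(C)C)[C@H]2OCc5ccccc5)cc1 | intermediate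
42 | 4-O-(tert-butyldimethylsilyl) ether of the target | Oc1ccc([C@H]2Oc3c(c(O)cc(O)c3[C@H]3c4c(O)cc(O)cc4O[C@@H](c4ccc(O)cc4)[C@H]3O)[C@@H](c3c(O)cc(O)c4c3O[C@@H](c3ccc(O)cc3)[C@@H](O)[C@@H]4O[Si](C)(C)C(C)(C)C)[C@H]2O)cc1 | intermediate
43 | ent-epiafzelechin-(4β→8)-epiafzelechin-(4α→8)-(2S,3S,4R)-2-(4-hydroxyphenyl)chromane-3,4,5,7-tetrol | Oc1ccc([C@H]2Oc3c(c(O)cc(O)c3[C@H]3c4c(O)cc(O)cc4O[C@@H](c4ccc(O)cc4)[C@H]3O)[C@@H](c3c(O)cc(O)c4c3O[C@@H](c3ccc(O)cc3)[C@@H](O)[C@@H]4O)[C@H]2O)cc1 | target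

**Step count and risks**

Total step count: 29. Longest linear sequence: 21 steps (steps 4–8, then 14–29).

Steps most likely to fail:

1. Step 27 (bears the label "Proposed new method:"). The silyl shift may not keep pace, so that the C4 alkoxide is consumed by side reactions, or released fluoride may strip the silyl group before or after ring closure (loss of the protecting group). The fallback uses known chemistry and sets out from 38. Bu4NF in THF removes the silyl ether and should give the trimer-stage 1,3-diol F1. KN(SiMe3)2 in THF/DMPU then closes ring C by the plain alkoxide SNAr already used in steps 16 and 22 and should give the benzylated trimer with free 4-hydroxyl F2. TBSOTf and 2,6-lutidine silylate O4, and the route is rejoined at 41.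

2. Step 28. Over-reduction is the danger: hydrogenolysis of the benzylic C4–O bond of unit B, possibly after loss of the silyl ether on the catalyst, together with incomplete removal of twelve benzyl groups. The fallback sets out from 41 and makes the carbinol last. Bu4NF gives the 4-ol (the compound F2 described above). Dess–Martin periodinane with pyridine should give the benzylated trimer 4-ketone F3. Hydrogenolysis over Pd(OH)2/C, which spares the aryl ketone, should give the polyphenolic trimer with a 2,3-cis dihydroflavonol end unit F4. Me4NBH(OAc)3 in MeCN/AcOH at −20 °C, bound to the 3-hydroxyl, delivers hydride to the same face of the ketone (hydroxyl-directed reduction) and should give the 3,4-trans diol, rejoining the route at 43.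

3. Step 26. Facial selectivity may be poor if magnesium chelation between the aldehyde oxygen and the α-benzyloxy group is incomplete with so large an aryl nucleophile. The fallback sets out from 38 obtained mixed with its C4 epimer and sets the centre by reduction instead of addition. Dess–Martin oxidation converges both epimers to the trimer-stage aryl ketone F5. KBH(s-Bu)3 in THF at −78 °C, which does not chelate, reduces it under Felkin–Anh control (hydride anti to the C–OBn bond) to the 3,4-syn carbinol, rejoining the route at 38.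

Further compounds
F1 | step 27 | trimer-stage 1,3-diol (38 without the silyl group) | c5ccccc5COc1ccc([C@H]2Oc3c(c(OCc5ccccc5)cc(OCc5ccccc5)c3[C@H]3c4c(OCc5ccccc5)cc(OCc5ccccc5)cc4O[C@@H](c4ccc(OCc5ccccc5)cc4)[C@H]3OCc5ccccc5)[C@@H](c3c(OCc5ccccc5)cc(OCc5ccccc5)c([C@@H](O)[C@H](OCc5ccccc5)[C@@H](O)c6ccc(OCc5ccccc5)cc6)c3F)[C@H]2OCc5ccccc5)cc1
F2 | step 27 | dodeca-O-benzyl trimer with free 4-hydroxyl in unit B | c5ccccc5COc1ccc([C@H]2Oc3c(c(OCc5ccccc5)cc(OCc5ccccc5)c3[C@H]3c4c(OCc5ccccc5)cc(OCc5ccccc5)cc4O[C@@H](c4ccc(OCc5ccccc5)cc4)[C@H]3OCc5ccccc5)[C@@H](c3c(OCc5ccccc5)cc(OCc5ccccc5)c4c3O[C@@H](c3ccc(OCc5ccccc5)cc3)[C@@H](OCc5ccccc5)[C@@H]4O)[C@H]2OCc5ccccc5)cc1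
F3 | step 28 | dodeca-O-benzyl trimer with unit B as 2,3-cis chroman-4-one | c5ccccc5COc1ccc([C@H]2Oc3c(c(OCc5ccccc5)cc(OCc5ccccc5)c3[C@H]3c4c(OCc5ccccc5)cc(OCc5ccccc5)cc4O[C@@H](c4ccc(OCc5ccccc5)cc4)[C@H]3OCc5ccccc5)[C@@H](c3c(OCc5ccccc5)cc(OCc5ccccc5)c4c3O[C@@H](c3ccc(OCc5ccccc5)cc3)[C@@H](OCc5ccccc5)C4=O)[C@H]2OCc5ccccc5)cc1
F4 | step 28 | polyphenolic trimer with unit B as 2,3-cis dihydroflavonol (4-ketone) | Oc1ccc([C@H]2Oc3c(c(O)cc(O)c3[C@H]3c4c(O)cc(O)cc4O[C@@H](c4ccc(O)cc4)[C@H]3O)[C@@H](c3c(O)cc(O)c4c3O[C@@H](c3ccc(O)cc3)[C@@H](O)C4=O)[C@H]2O)cc1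
F5 | step 26 | trimer-stage aryl ketone (38 with C=O in place of the carbinol) | c5ccccc5COc1ccc([C@H]2Oc3c(c(OCc5ccccc5)cc(OCc5ccccc5)c3[C@H]3c4c(OCc5ccccc5)cc(OCc5ccccc5)cc4O[C@@H](c4ccc(OCc5ccccc5)cc4)[C@H]3OCc5ccccc5)[C@@H](c3c(OCc5ccccc5)cc(OCc5ccccc5)c(C(=O)[C@H](OCc5ccccc5)[C@@H](O[Si](C)(C)C(C)(C)C)c6ccc(OCc5ccccc5)cc6)c3F)[C@H]2OCc5ccccc5)cc1
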